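Line the four set-ups up and ask what a gap wider than the margin would take.

| setting | north-east | south-west | east | north-west |
|---|---|---|---|---|
| substrate | 0.13 M | 0.13 M (fed, over 20.0 s) | 0.13 M | 0.13 M |
| coupling partner | 0.195 M | 0.195 M | 0.195 M | 0.195 M |
| initiator | 1.3 mM | 1.3 mM | 1.3 mM | 1.3 mM |
| time | 20 s | 20 s | 20 s |  |
| remark | a closed flask charged with all of it at once and left for 20 s | a stirred flask in which substrate is dosed at a steady rate over 20.0 s without added volume, worked up at 20 s | plug flow through a tube for 20 s, no back-mixing | a single well-mixed tank run continuously and read at steady state, 20 s in it on average |

    initiator → 2 initiating radical (k1 = 2.98 × 10⁻⁴ s⁻¹)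
    substrate + initiating radical → capped initiator + first chain carrier (k2 = 5.06 × 10⁶ L mol⁻¹ s⁻¹)
    coupling partner + first chain carrier → target + second chain carrier (k3 = 3.36 × 10⁶ L mol⁻¹ s⁻¹)
    substrate + second chain carrier → by-product + first chain carrier (k4 = 1.18 × 10⁵ L mol⁻¹ s⁻¹)
    2 first chain carrier → ended chains (k5 = 1 × 10⁶ L mol⁻¹ s⁻¹)
    coupling partner ⇌ dormant form (K6 = 0.424, k6 = 0.0286 s⁻¹)
    substrate + target → side product (k7 = 0.152 L mol⁻¹ s⁻¹)

- in percentages every species weighs as the substrate in it: one ended chains or side product counts as two
- two of one species on the left: rate k times its square, two consumed each time
- the stated concentrations are those of everything mixed, before any reaction; amounts are the same in each set-up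
- the feed brings no volume worth counting
- run time (north-east): 20 s

- the set-up with the highest amount of target at the outlet or at the end, in percent of the substrate put in ("none" if the first two lie within 2 percentage points) (north-east / south-west / east / north-west / none)
- amount of target at the outlet or at the end, in percent of the substrate put in, north-east
- amount of target at the outlet or at the end, in percent of the substrate put in, south-west
- amount of target at the outlet or at the end, in percent of the substrate put in, east
- amount of target at the outlet or at the end, in percent of the substrate put in, north-west

A plug in the east tube is a closed flask for 20 s, so east and north-east share one history, and the contest is between charging at once and spreading the substrate out. Turned round, one side leads only if the losses differ by more than 2 percentage points, so I compute only the losses from a full yield of target.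

The first chain carrier meets coupling partner at 6.55 × 10⁵ s⁻¹, and the second meets substrate at 15300 s⁻¹, so the second chain carrier is the resting state. Substrate then decays pseudo-first-order at 1.18 × 10⁵ L mol⁻¹ s⁻¹ times [second chain carrier], and that concentration grows linearly, two radicals per initiator broken. Hence a single charge falls as a Gaussian in time. Its width is the chain clock, one over the square root of initiator constant, chain constant and initiator charge multiplied: 4.68 s, the time in which a charge falls by the factor e.

That is shorter than the run, so north-east finishes its substrate. Integrating the side step over the Gaussian, the side product, counted double, comes to about 0.5 times 0.152 L mol⁻¹ s⁻¹, 0.13 M and the clock: 4.62%, leaving target near 95.4%.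

With feeding, or in the tank, [substrate] rides at feed over consumption. The leftover is the clock squared over twice the time squared, 2.73%. Side product reckoned with that [substrate] from the first moment adds 2.16%, but in south-west the early [substrate] is capped by what has been fed, so I take this figure as the top of a range that starts at nothing. The spread-out losses then lie between 2.73% and 4.89%, and the charged-at-once loss of 4.62% lies inside that range. The widest gap, at the low end, is 1.9 points, less than the margin, so I expect a tie.

The forecast says none, with 99.3%, 95.7%, 99.3% and 95.3% in the order asked, reasoning from “the substrate gone in about a second”, and my closed-flask figure lies below its.

The simulation gives 95.4%, 95.6%, 95.4% and 95.3%, in that order, and best: none. In south-west the clock put the substrate's half-life at the end of dosing at 0.380 s; the flask reads 0.38 s at 20.0 s, far shorter than the dosing time of 20.0 s, and holds 2.81% of substrate against the reckoned 2.73%. In the neighbouring flask, south-west with 5.2 × 10⁻⁴ M of initiator, the clock lengthens to 7.40 s, which reckons a leftover of 6.85%, and that flask holds 7.4%.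

The rate constants are assumed; the flask was simulated.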